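The benzene ring is built, not decorated. Counting from the carboxyl carbon (C1), ring atoms C1, C2, C3 and C6 come from a coumalate ester that already carries the protected hydroxyprenyl chain on pyrone C3. C4 with its oxygen and C5 with the long chain come from a chiral triisopropylsilyl ynol ether. One thermal operation forms C5–C6 and C3–C4, expels CO2 and gives the 1,3,4,5-substituted arene without an oxidant. It exploits the para relation between the C4 oxygen and the C1 carboxyl, which mirrors the donor–acceptor polarity of alkyne and pyrone. The epimerisable enone is attached only afterwards, under near-neutral conditions.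

Key step: step 12

Remark on the chemistry: the carbinol carbon formed in the chromium-mediated coupling and the two bridgehead carbons of the transient bridged lactone are erased by the events that follow, so these compounds are carried as mixtures of epimers and drawn without descriptors at those atoms.

Step 1
Reactants: 1 coumalic acid
Product: 3 2-(trimethylsilyl)ethyl 2-oxo-2H-pyran-5-carboxylate, via coumaloyl chloride 2 (not isolated)
Conditions: (COCl)2, DMF (cat.), CH2Cl2, 0 °C to rt, evaporate; Me3SiCH2CH2OH, pyridine (1.05 equiv), CH2Cl2, 0 °C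
Reagents that add atoms: 2-(trimethylsilyl)ethanol C[Si](C)(C)CCO; oxalyl chloride O=C(Cl)C(=O)Cl (chlorine of 2 only)
Why: Esterification through the acyl chloride is the established entry to coumalate esters and keeps out the strong bases and nucleophiles that open the pyrone at C6; the silylethyl ester is chosen so that fluoride frees the acid in the last step.

Step 2
Reactants: 3 2-(trimethylsilyl)ethyl coumalate
Product: 4 2-(trimethylsilyl)ethyl 3-bromo-2-oxo-2H-pyran-5-carboxylate
Conditions: Br2 (1.1 equiv), NaOAc (1.2 equiv), AcOH, 50 °C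
Reagents that add atoms: bromine BrBr
Why: Electrophilic bromination (addition–elimination) of 2-pyrones goes to C3 or C5, so with C5 blocked by the ester only C3 should react, and acetate takes up the HBr that could otherwise attack the silylethyl ester.

Step 3
Reactants: 5 isoprene monoxide (racemic 2-methyl-2-vinyloxirane)
Product: 6 (E)-4-chloro-2-methylbut-2-en-1-ol
Conditions: TiCl4 (1.2 equiv), CH2Cl2, −85 °C; aq. HCl quench
Reagents that add atoms: titanium tetrachloride Cl[Ti](Cl)(Cl)Cl
Why: Lewis-acid-promoted SN2' opening of the vinyl oxirane by chloride runs through the s-trans conformer of the titanium-bound epoxide and is a known route to this chloro alcohol, which fixes the E geometry of the trisubstituted alkene.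

Step 4
Reactants: 6 (E)-4-chloro-2-methylbut-2-en-1-ol
Product: 7 (E)-tert-butyl[(4-chloro-2-methylbut-2-en-1-yl)oxy]diphenylsilane
Conditions: t-BuPh2SiCl, imidazole, CH2Cl2, 0 °C
Reagents that add atoms: tert-butyldiphenylsilyl chloride CC(C)(C)[Si](Cl)(c1ccccc1)c1ccccc1
Why: Standard silylation of a primary alcohol is fast enough at 0 °C to outrun N-alkylation of imidazole by the allylic chloride, and the TBDPS group is chosen because it outlasts the acidic methanolysis of step 13.

Step 5
Reactants: 7 allylic chloride TBDPS ether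
Product: 8 (E)-tert-butyl{[2-methyl-4-(tributylstannyl)but-2-en-1-yl]oxy}diphenylsilane
Conditions: Bu3SnH, LiN(i-Pr)2, THF, 0 °C; then 7, −78 °C; chromatography on Et3N-deactivated silica
Reagents that add atoms: tributyltin hydride CCCC[SnH](CCCC)CCCC (used as Bu3SnLi)
Why: SN2 displacement of a primary allylic chloride by a stannyl anion is the standard preparation of prenyl-type stannanes and should leave the alkene geometry and the silyl ether untouched.

Step 6
Reactants: 4 3-bromocoumalate ester; 8 allylstannane
Product: 9 2-(trimethylsilyl)ethyl 3-[(E)-4-(tert-butyldiphenylsilyloxy)-3-methylbut-2-enyl]-2-oxo-2H-pyran-5-carboxylate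
Conditions: 8 (1.2 equiv), Pd2(dba)3 (2.5 mol %), AsPh3 (20 mol %), NMP, 50 °C
Reagents that add atoms: none
Why: Stille coupling of 3-bromo-2-pyrones runs under neutral conditions that the ring tolerates, and the pyronyl(η3-allyl)palladium intermediate should reductively eliminate at the unsubstituted allyl terminus to give the linear E product.

Step 7
Reactants: 10 methyl (S)-3-hydroxy-2-methylpropanoate
Product: 11 methyl (S)-3-(tert-butyldimethylsilyloxy)-2-methylpropanoate
Conditions: t-BuMe2SiCl, imidazole, CH2Cl2, rt
Reagents that add atoms: tert-butyldimethylsilyl chloride CC(C)(C)[Si](C)(C)Cl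
Why: Routine silylation of the primary alcohol under weakly basic conditions does not touch the α-stereocentre, which is the only stereocentre of the target and comes from the chiral pool.

Step 8
Reactants: 11 silylated hydroxy ester
Product: 12 (S)-3-(tert-butyldimethylsilyloxy)-2-methylpropanal
Conditions: i-Bu2AlH (1.05 equiv), CH2Cl2, −78 °C; MeOH, aq. potassium sodium tartrate
Reagents that add atoms: none
Why: Partial reduction of the ester with diisobutylaluminium hydride stops at the stable tetrahedral aluminium hemiacetal at −78 °C, and the aldehyde is used at once so that the α-centre should not epimerise.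

Step 9
Reactants: 12 (S)-aldehyde
Product: 13 ethyl (R,E)-5-(tert-butyldimethylsilyloxy)-4-methylpent-2-enoate
Conditions: Ph3P=CHCO2Et, CH2Cl2, rt
Reagents that add atoms: ethyl (triphenylphosphoranylidene)acetate CCOC(=O)C=P(c1ccccc1)(c1ccccc1)c1ccccc1
Why: Wittig olefination with a stabilised, barely basic ylide adds two carbons without enolising the aldehyde, and the descriptor changes from S to R only because the CIP ranking of the substituents changes.

Step 10
Reactants: 13 enoate
Product: 14 ethyl (R)-5-(tert-butyldimethylsilyloxy)-4-methylpentanoate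
Conditions: H2 (1 atm), Pd/C, EtOAc, rt
Reagents that add atoms: none
Why: Catalytic hydrogenation of the conjugated alkene in a non-protic solvent leaves the TBS ether and the stereocentre alone.

Step 11
Reactants: 14 saturated ethyl ester
Product: 17 tert-butyldimethyl{[(2R)-2-methyl-6-(triisopropylsilyloxy)hex-5-yn-1-yl]oxy}silane, via lithium dibromoenolate 15 (not isolated), via lithium ynolate 16 (not isolated)
Conditions: CH2Br2, lithium 2,2,6,6-tetramethylpiperidide, THF, −78 °C; 14; LiN(SiMe3)2, −78 °C; n-BuLi, −78 °C to rt; i-Pr3SiCl, 0 °C to rt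
Reagents that add atoms: dibromomethane BrCBr; triisopropylsilyl chloride CC(C)[Si](Cl)(C(C)C)C(C)C
Why: In this Kowalski homologation, acylation of LiCHBr2 and enolisation give 15, bromine–lithium exchange triggers the 1,2-alkyl shift to ynolate 16, and the bulky chlorosilane is known to silylate such ynolates on oxygen, all three carbons away from the stereocentre.

Step 12
Reactants: 9 3-allylated coumalate ester; 17 siloxyalkyne
Product: 19 2-(trimethylsilyl)ethyl 3-[(E)-4-(tert-butyldiphenylsilyloxy)-3-methylbut-2-enyl]-5-[(3R)-4-(tert-butyldimethylsilyloxy)-3-methylbutyl]-4-(triisopropylsilyloxy)benzoate, via bridged lactone 18 (not isolated)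
Conditions: 17 (1.5 equiv), toluene (0.5 M), BHT (cat.), argon, sealed tube, 120 °C
Reagents that add atoms: none
Why: In this inverse-electron-demand Diels–Alder reaction the alkyl-bearing alkyne carbon of 17, the nucleophilic end of the ynol ether, bonds to pyrone C6, the diene terminus that feels both carbonyl groups, and the oxygen-bearing carbon closes on pyrone C3 in one asynchronous [4+2] event to give the 2-oxabicyclo[2.2.2]octadienone 18. Lactone 18 then sheds CO2 in a retro-[4+2] step that is irreversible and aromatising, so no oxidant is needed. The closest known reaction type is the cycloaddition–decarboxylation of coumalate esters with ynamines, alkoxyalkynes, ketene acetals and enol ethers, which places the donor para to the ester, and silyl ynol ethers are established partners in benzannulations with 2-pyrones, electron-poor azadienes and vinylketenes. The benzene ring is closed intermolecularly as a union of four atoms (pyrone C3 to C6) with two (the alkyne carbons), both new bonds being ring bonds. No lasting stereocentre is made, because the bridgeheads of 18 vanish with the CO2 and the methyl-bearing centre sits in a saturated chain that neutral heating cannot disturb. The step needs regioselectivity, secured by the matched polarity (ester and lactone carbonyl both activate C6, while the alkyl group makes C3 the less electrophilic end), and chemoselectivity over [2+2] addition and over the side-chain alkene, secured by CO2 loss as an irreversible sink and by the much higher nucleophilicity of the ynol ether.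

Step 13
Reactants: 19 fully protected benzoate
Product: 20 2-(trimethylsilyl)ethyl 3-[(E)-4-(tert-butyldiphenylsilyloxy)-3-methylbut-2-enyl]-5-[(3R)-4-hydroxy-3-methylbutyl]-4-(triisopropylsilyloxy)benzoate
Conditions: camphorsulfonic acid (10 mol %), MeOH/CH2Cl2 1:1, 0 °C
Reagents that add atoms: none
Why: Acid-catalysed methanolysis sorts silyl ethers by bulk and type, so the primary alkyl TBS ether should go first while the TBDPS ether, the doubly ortho-flanked aryl TIPS ether and the silylethyl ester stay.

Step 14
Reactants: 20 primary alcohol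
Product: 21 2-(trimethylsilyl)ethyl 3-[(E)-4-(tert-butyldiphenylsilyloxy)-3-methylbut-2-enyl]-5-[(3R)-3-methyl-4-oxobutyl]-4-(triisopropylsilyloxy)benzoate
Conditions: Dess–Martin periodinane, CH2Cl2, 0 °C to rt; used directly
Reagents that add atoms: none
Why: Dess–Martin oxidation stops at the aldehyde and is non-basic, so the α-methyl centre should keep its configuration.

Step 15
Reactants: 22 2-methylbut-3-yn-2-ol
Product: 23 triethyl[(2-methylbut-3-yn-2-yl)oxy]silane
Conditions: Et3SiOTf, 2,6-lutidine, CH2Cl2, 0 °C
Reagents that add atoms: triethylsilyl triflate CC[Si](CC)(CC)OS(=O)(=O)C(F)(F)F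
Why: Silyl triflate silylation copes with the tertiary alcohol, removes the only protic group that could quench the alkenylchromium species of step 17, and the ether leaves with the other silicon groups in step 19.

Step 16
Reactants: 23 propargylic TES ether
Product: 25 (E)-triethyl[(4-iodo-2-methylbut-3-en-2-yl)oxy]silane, via (E)-alkenylstannane 24 (not isolated)
Conditions: Bu3SnH, PdCl2(PPh3)2 (2 mol %), THF, 0 °C to rt; then I2, CH2Cl2, 0 °C
Reagents that add atoms: iodine II; tributyltin hydride CCCC[SnH](CCCC)CCCC (tin group of 24 only)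
Why: Palladium-catalysed syn-hydrostannation puts tin on the terminal carbon, away from the bulky quaternary centre, and iododestannylation proceeds with retention, which sets the E geometry of the future enone.

Step 17
Reactants: 21 aldehyde; 25 (E)-alkenyl iodide
Product: 26 2-(trimethylsilyl)ethyl 3-[(E)-4-(tert-butyldiphenylsilyloxy)-3-methylbut-2-enyl]-5-[(3R,5E)-4-hydroxy-3,7-dimethyl-7-(triethylsilyloxy)oct-5-enyl]-4-(triisopropylsilyloxy)benzoate (both epimers at side-chain C4)
Conditions: 25 (2.5 equiv), CrCl2 (6 equiv), NiCl2 (cat.), DMSO, rt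
Reagents that add atoms: none
Why: In the Nozaki–Hiyama–Kishi coupling zerovalent nickel inserts into the C–I bond with retention, transmetalation gives a weakly basic alkenyl species of trivalent chromium that adds to the aldehyde without enolising it and ignores the ester, and the new carbinol centre needs no control because step 18 removes it.

Step 18
Reactants: 26 allylic alcohol
Product: 27 2-(trimethylsilyl)ethyl 3-[(E)-4-(tert-butyldiphenylsilyloxy)-3-methylbut-2-enyl]-5-[(3R,5E)-3,7-dimethyl-4-oxo-7-(triethylsilyloxy)oct-5-enyl]-4-(triisopropylsilyloxy)benzoate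
Conditions: Dess–Martin periodinane, CH2Cl2, 0 °C to rt
Reagents that add atoms: none
Why: Dess–Martin oxidation of the secondary allylic alcohol converges both epimers on the E enone under non-basic conditions that spare the adjacent stereocentre, the silyl ethers and the trisubstituted alkene.

Step 19
Reactants: 27 protected enone
Product: 28 4-hydroxy-3-[(E)-4-hydroxy-3-methylbut-2-enyl]-5-[(3R,5E)-7-hydroxy-3,7-dimethyl-4-oxooct-5-enyl]benzoic acid (target)
Conditions: Bu4NF/AcOH (1:1, 8 equiv each), THF, 0 °C to rt; pH 4 buffer work-up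
Reagents that add atoms: none
Why: Fluoride-induced desilylation of the three silyl ethers and β-elimination of the silylethyl ester (to ethene and Me3SiF) free all four groups at once, and the equimolar acetic acid keeps the medium below the basicity at which the ketone α-carbon would epimerise or alkoxide would add to the enone.

Compound list
1 | coumalic acid (2-oxo-2H-pyran-5-carboxylic acid) | O=C(O)C1=COC(=O)C=C1 | starting material
2 | coumaloyl chloride (2-oxo-2H-pyran-5-carbonyl chloride) | O=C(Cl)C1=COC(=O)C=C1 | intermediate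
3 | 2-(trimethylsilyl)ethyl 2-oxo-2H-pyran-5-carboxylate | C[Si](C)(C)CCOC(=O)C1=COC(=O)C=C1 | intermediate
4 | 2-(trimethylsilyl)ethyl 3-bromo-2-oxo-2H-pyran-5-carboxylate | C[Si](C)(C)CCOC(=O)C1=COC(=O)C(Br)=C1 | intermediate
5 | isoprene monoxide (2-methyl-2-vinyloxirane, racemic) | CC1(C=C)CO1 | starting material
6 | (E)-4-chloro-2-methylbut-2-en-1-ol | C/C(=C\CCl)CO | intermediate
7 | (E)-tert-butyl[(4-chloro-2-methylbut-2-en-1-yl)oxy]diphenylsilane | C/C(=C\CCl)CO[Si](c1ccccc1)(c1ccccc1)C(C)(C)C | intermediate
8 | (E)-tert-butyl{[2-methyl-4-(tributylstannyl)but-2-en-1-yl]oxy}diphenylsilane | C/C(=C\C[Sn](CCCC)(CCCC)CCCC)CO[Si](c1ccccc1)(c1ccccc1)C(C)(C)C | intermediate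
9 | 2-(trimethylsilyl)ethyl 3-[(E)-4-(tert-butyldiphenylsilyloxy)-3-methylbut-2-enyl]-2-oxo-2H-pyran-5-carboxylate | C[Si](C)(C)CCOC(=O)C1=COC(=O)C(C/C=C(\C)CO[Si](c2ccccc2)(c2ccccc2)C(C)(C)C)=C1 | intermediate
10 | methyl (S)-3-hydroxy-2-methylpropanoate | COC(=O)[C@@H](C)CO | starting material
11 | methyl (S)-3-(tert-butyldimethylsilyloxy)-2-methylpropanoate | COC(=O)[C@@H](C)CO[Si](C)(C)C(C)(C)C | intermediate
12 | (S)-3-(tert-butyldimethylsilyloxy)-2-methylpropanal | O=C[C@@H](C)CO[Si](C)(C)C(C)(C)C | intermediate
13 | ethyl (R,E)-5-(tert-butyldimethylsilyloxy)-4-methylpent-2-enoate | CCOC(=O)/C=C/[C@@H](C)CO[Si](C)(C)C(C)(C)C | intermediate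
14 | ethyl (R)-5-(tert-butyldimethylsilyloxy)-4-methylpentanoate | CCOC(=O)CC[C@@H](C)CO[Si](C)(C)C(C)(C)C | intermediate
15 | lithium (5R)-1,1-dibromo-6-(tert-butyldimethylsilyloxy)-5-methylhex-1-en-2-olate | [Li+].[O-]C(=C(Br)Br)CC[C@@H](C)CO[Si](C)(C)C(C)(C)C | intermediate
16 | lithium (5R)-6-(tert-butyldimethylsilyloxy)-5-methylhex-1-yn-1-olate | [Li+].[O-]C#CCC[C@@H](C)CO[Si](C)(C)C(C)(C)C | intermediate
17 | tert-butyldimethyl{[(2R)-2-methyl-6-(triisopropylsilyloxy)hex-5-yn-1-yl]oxy}silane | CC(C)[Si](OC#CCC[C@@H](C)CO[Si](C)(C)C(C)(C)C)(C(C)C)C(C)C | intermediate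
18 | 2-(trimethylsilyl)ethyl 4-[(E)-4-(tert-butyldiphenylsilyloxy)-3-methylbut-2-enyl]-7-[(3R)-4-(tert-butyldimethylsilyloxy)-3-methylbutyl]-3-oxo-8-(triisopropylsilyloxy)-2-oxabicyclo[2.2.2]octa-5,7-diene-6-carboxylate (bridgeheads undefined) | O=C1OC2C(C(=O)OCC[Si](C)(C)C)=CC1(C/C=C(\C)CO[Si](c1ccccc1)(c1ccccc1)C(C)(C)C)C(O[Si](C(C)C)(C(C)C)C(C)C)=C2CC[C@@H](C)CO[Si](C)(C)C(C)(C)C | intermediate
19 | 2-(trimethylsilyl)ethyl 3-[(E)-4-(tert-butyldiphenylsilyloxy)-3-methylbut-2-enyl]-5-[(3R)-4-(tert-butyldimethylsilyloxy)-3-methylbutyl]-4-(triisopropylsilyloxy)benzoate | C[Si](C)(C)CCOC(=O)c1cc(C/C=C(\C)CO[Si](c2ccccc2)(c2ccccc2)C(C)(C)C)c(O[Si](C(C)C)(C(C)C)C(C)C)c(CC[C@@H](C)CO[Si](C)(C)C(C)(C)C)c1 | intermediate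
20 | 2-(trimethylsilyl)ethyl 3-[(E)-4-(tert-butyldiphenylsilyloxy)-3-methylbut-2-enyl]-5-[(3R)-4-hydroxy-3-methylbutyl]-4-(triisopropylsilyloxy)benzoate | C[Si](C)(C)CCOC(=O)c1cc(C/C=C(\C)CO[Si](c2ccccc2)(c2ccccc2)C(C)(C)C)c(O[Si](C(C)C)(C(C)C)C(C)C)c(CC[C@@H](C)CO)c1 | intermediate
21 | 2-(trimethylsilyl)ethyl 3-[(E)-4-(tert-butyldiphenylsilyloxy)-3-methylbut-2-enyl]-5-[(3R)-3-methyl-4-oxobutyl]-4-(triisopropylsilyloxy)benzoate | C[Si](C)(C)CCOC(=O)c1cc(C/C=C(\C)CO[Si](c2ccccc2)(c2ccccc2)C(C)(C)C)c(O[Si](C(C)C)(C(C)C)C(C)C)c(CC[C@@H](C)C=O)c1 | intermediate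
22 | 2-methylbut-3-yn-2-ol | CC(C)(O)C#C | starting material
23 | triethyl[(2-methylbut-3-yn-2-yl)oxy]silane | CC[Si](CC)(CC)OC(C)(C)C#C | intermediate
24 | (E)-triethyl{[2-methyl-4-(tributylstannyl)but-3-en-2-yl]oxy}silane | CC[Si](CC)(CC)OC(C)(C)/C=C/[Sn](CCCC)(CCCC)CCCC | intermediate
25 | (E)-triethyl[(4-iodo-2-methylbut-3-en-2-yl)oxy]silane | CC[Si](CC)(CC)OC(C)(C)/C=C/I | intermediate
26 | 2-(trimethylsilyl)ethyl 3-[(E)-4-(tert-butyldiphenylsilyloxy)-3-methylbut-2-enyl]-5-[(3R,5E)-4-hydroxy-3,7-dimethyl-7-(triethylsilyloxy)oct-5-enyl]-4-(triisopropylsilyloxy)benzoate (carbinol epimers) | C[Si](C)(C)CCOC(=O)c1cc(C/C=C(\C)CO[Si](c2ccccc2)(c2ccccc2)C(C)(C)C)c(O[Si](C(C)C)(C(C)C)C(C)C)c(CC[C@@H](C)C(O)/C=C/C(C)(C)O[Si](CC)(CC)CC)c1 | intermediate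
27 | 2-(trimethylsilyl)ethyl 3-[(E)-4-(tert-butyldiphenylsilyloxy)-3-methylbut-2-enyl]-5-[(3R,5E)-3,7-dimethyl-4-oxo-7-(triethylsilyloxy)oct-5-enyl]-4-(triisopropylsilyloxy)benzoate | C[Si](C)(C)CCOC(=O)c1cc(C/C=C(\C)CO[Si](c2ccccc2)(c2ccccc2)C(C)(C)C)c(O[Si](C(C)C)(C(C)C)C(C)C)c(CC[C@@H](C)C(=O)/C=C/C(C)(C)O[Si](CC)(CC)CC)c1 | intermediate
28 | 4-hydroxy-3-[(E)-4-hydroxy-3-methylbut-2-enyl]-5-[(3R,5E)-7-hydroxy-3,7-dimethyl-4-oxooct-5-enyl]benzoic acid (CNP0120226.1) | C/C(=C\Cc1cc(C(=O)O)cc(CC[C@@H](C)C(=O)/C=C/C(C)(C)O)c1O)CO | target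

Total step count: 19.
Longest linear sequence: 11 steps, from 10 (steps 7 to 14, then 17 to 19).

Steps most likely to fail

1. Step 12.
- **What may go wrong:** closure of the second bond at the alkyl-bearing pyrone carbon, next to the bulky silyloxy group, may be slow. Silyl migration of the ynol ether to a silylketene, [2+2] addition or leakage of regiochemistry could then overtake the cycloaddition.
- **Fallback:** it sets out from bromopyrone 4 and siloxyalkyne 17 and runs the ring construction before the allylation. Bromine is smaller than the allyl chain and lowers the diene LUMO, so heating the two in toluene should give the bridged bromo lactone F1. Loss of CO2 from it gives 2-(trimethylsilyl)ethyl 3-bromo-5-[(3R)-4-(tert-butyldimethylsilyloxy)-3-methylbutyl]-4-(triisopropylsilyloxy)benzoate F2. Stille allylation of this aryl bromide with stannane 8 (Pd(PPh3)4, DMF, 90 °C) comes back to the route at 19.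
- **Precedent:** both the cycloaddition–decarboxylation of 3-bromocoumalates and the Stille prenylation of ortho-oxygenated aryl bromides are known chemistry.

2. Step 6.
- **What may go wrong:** allyl transfer through the substituted terminus, erosion of the alkene geometry by π-allyl isomerisation, migration of the alkene into conjugation, or opening of the pyrone during a slow coupling.
- **Fallback:** it reverses the polarity of the coupling and sets out from 4 and allylic chloride 7. Palladium-catalysed stannylation of 4 with Me3SnSnMe3 (Pd(PPh3)4, dioxane, 90 °C) should give 2-(trimethylsilyl)ethyl 2-oxo-3-(trimethylstannyl)-2H-pyran-5-carboxylate F3. This is then coupled with 7 (Pd2(dba)3, tri(2-furyl)phosphine, THF, 40 °C). The π-allylpalladium now arises from the chloride and should accept the pyronyl group at its unhindered end, which comes back at 9.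

3. Step 11.
- **What may go wrong:** incomplete rearrangement of the carbenoid, silylation on carbon instead of oxygen, or hydrolysis of the ynol ether during isolation.
- **Fallback:** it sets out from 14 and reaches the ynolate by oxidation of an acetylide instead of by ester homologation. Reduction with i-Bu2AlH at −78 °C gives (R)-5-(tert-butyldimethylsilyloxy)-4-methylpentanal F4. Seyferth–Gilbert homologation with the Ohira–Bestmann reagent (K2CO3, MeOH) gives (R)-tert-butyldimethyl[(2-methylhex-5-yn-1-yl)oxy]silane F5. n-BuLi converts this into its lithium acetylide F6, and lithium tert-butyl peroxide (from t-BuOOH and LiN(SiMe3)2, THF, −78 to 0 °C) oxidises that acetylide. The route is rejoined at ynolate 16, which is trapped with i-Pr3SiOTf to give 17.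

Further compounds
F1 | step 12 | 2-(trimethylsilyl)ethyl 4-bromo-7-[(3R)-4-(tert-butyldimethylsilyloxy)-3-methylbutyl]-3-oxo-8-(triisopropylsilyloxy)-2-oxabicyclo[2.2.2]octa-5,7-diene-6-carboxylate (bridgeheads undefined) | O=C1OC2C(C(=O)OCC[Si](C)(C)C)=CC1(Br)C(O[Si](C(C)C)(C(C)C)C(C)C)=C2CC[C@@H](C)CO[Si](C)(C)C(C)(C)C
F2 | step 12 | 2-(trimethylsilyl)ethyl 3-bromo-5-[(3R)-4-(tert-butyldimethylsilyloxy)-3-methylbutyl]-4-(triisopropylsilyloxy)benzoate | C[Si](C)(C)CCOC(=O)c1cc(Br)c(O[Si](C(C)C)(C(C)C)C(C)C)c(CC[C@@H](C)CO[Si](C)(C)C(C)(C)C)c1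
F3 | step 6 | 2-(trimethylsilyl)ethyl 2-oxo-3-(trimethylstannyl)-2H-pyran-5-carboxylate | C[Si](C)(C)CCOC(=O)C1=COC(=O)C([Sn](C)(C)C)=C1
F4 | step 11 | (R)-5-(tert-butyldimethylsilyloxy)-4-methylpentanal | O=CCC[C@@H](C)CO[Si](C)(C)C(C)(C)C
F5 | step 11 | (R)-tert-butyldimethyl[(2-methylhex-5-yn-1-yl)oxy]silane | C#CCC[C@@H](C)CO[Si](C)(C)C(C)(C)C
F6 | step 11 | lithium acetylide of F5, [(5R)-6-(tert-butyldimethylsilyloxy)-5-methylhex-1-yn-1-yl]lithium | [Li]C#CCC[C@@H](C)CO[Si](C)(C)C(C)(C)C
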